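**Retrosynthetic overview**
1. The O7 ester is cut to the bicyclic C7 alcohol and a C10 ynoic acid; the Z-4-oxo-2-enoate is unmasked last by semihydrogenation of the ynone.
2. Ring B (δ-lactone, O5–C1) is opened and C2–C3 is cut by a chelation-controlled anti-aldol of a propanethioate on the C3 aldehyde of ring A.
3. The strategy rests on C4 of ring A (tetrahydropyran): a fully substituted ether carbon bonded to O8, a methyl, C5 and C3, with C3 at the carbonyl level. O8–C4 is cut back to a hydroxy ketene dithioacetal, closed in the forward sense by anodic oxidation with methanol capping C3.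
4. The acyclic C3–C9 chain comes from ethyl (S)-lactate (C8), an auxiliary-controlled syn-aldol (C6, C7), a chelation-controlled ketone reduction (C5) and a Peterson olefination (C3).
5. Ring order: ring A in step 12, then ring B in step 17.

Key step: step 12

Remark: atoms are numbered C1 (lactone carbonyl) to C9 (methyl on C8), oxygens after their carbon; CIP descriptors are given per compound and may change with substituent priority while the geometry stays the same. The side-chain carbinol carbon is carried as a racemate because it ends as a ketone.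

**Step 1**
Reactants: 1 ethyl (S)-lactate
Product: 2 ethyl (S)-2-(triethylsilyloxy)propanoate
Conditions: Et3SiCl, imidazole, DMF, 0 °C to rt
Reagents that add atoms: chlorotriethylsilane, CC[Si](Cl)(CC)CC
Why: Routine O-silylation of a secondary alcohol; the triethylsilyl group is chosen so that fluoride can later free O8 while a tert-butyldimethylsilyl ether at O5 stays.

**Step 2**
Reactants: 2 ethyl (S)-2-(triethylsilyloxy)propanoate
Product: 3 (S)-2-(triethylsilyloxy)propanal
Conditions: i-Bu2AlH, CH2Cl2, −78 °C; MeOH, then aq. KNaC4H4O6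
Reagents that add atoms: none
Why: Partial ester reduction with i-Bu2AlH stops at the aldehyde because the tetrahedral aluminate survives at −78 °C; the aldehyde is used at once so that C8 does not epimerise.

**Step 3**
Reactants: 3 (S)-2-(triethylsilyloxy)propanal; 4 (R)-4-benzyl-3-propanoyl-1,3-oxazolidin-2-one
Product: 6 (R)-4-benzyl-3-[(2R,3R,4S)-3-hydroxy-2-methyl-4-(triethylsilyloxy)pentanoyl]-1,3-oxazolidin-2-one, via dibutylboron Z-enolate 5 (not isolated)
Conditions: 4, n-Bu2BOTf, i-Pr2NEt, CH2Cl2, 0 °C; 3, −78 to 0 °C; pH 7 buffer, MeOH, H2O2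
Reagents that add atoms: none
Why: Evans syn-aldol reaction: the Z-boron enolate reacts through a Zimmerman–Traxler chair on the face away from the benzyl group, which sets C6 (R) and C7 (R) syn, in the 7,8-anti sense that the α-silyloxy aldehyde also favours.

**Step 4**
Reactants: 6 aldol imide
Product: 7 (2R,3R,4S)-3-hydroxy-N-methoxy-N,2-dimethyl-4-(triethylsilyloxy)pentanamide
Conditions: MeNHOMe·HCl, AlMe3, CH2Cl2, −20 to 0 °C
Reagents that add atoms: N,O-dimethylhydroxylamine hydrochloride, CNOC.Cl
Why: Aluminium amide transamidation of the aldol imide to the Weinreb amide, assisted by the free β-hydroxyl; no stereocentre is touched.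

**Step 5**
Reactants: 7 hydroxy Weinreb amide
Product: 8 (2R,3R,4S)-3-(benzyloxy)-N-methoxy-N,2-dimethyl-4-(triethylsilyloxy)pentanamide
Conditions: 2-benzyloxy-1-methylpyridinium triflate, MgO, PhCF3, 83 °C
Reagents that add atoms: 2-benzyloxy-1-methylpyridinium triflate, C[n+]1ccccc1OCc1ccccc1.[O-]S(=O)(=O)C(F)(F)F
Why: Benzyl transfer under neutral conditions protects O7 without forming an alkoxide, so neither retro-aldol cleavage nor silyl migration from O8 to O7 should occur.

**Step 6**
Reactants: 8 benzyloxy Weinreb amide; 9 isopropenylmagnesium bromide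
Product: 10 (4R,5R,6S)-5-(benzyloxy)-2,4-dimethyl-6-(triethylsilyloxy)hept-1-en-3-one
Conditions: THF, −20 to 0 °C; cold aq. NH4Cl
Reagents that add atoms: none
Why: Weinreb ketone synthesis: the magnesium chelate of the tetrahedral adduct holds until the quench, which prevents a second addition and epimerisation at C6.

**Step 7**
Reactants: 10 enone
Product: 11 (3S,4S,5R,6S)-5-(benzyloxy)-2,4-dimethyl-6-(triethylsilyloxy)hept-1-en-3-ol
Conditions: Zn(BH4)2, Et2O, −30 °C
Reagents that add atoms: none
Why: Chelation-controlled 1,2-reduction: zinc bridges the C5 carbonyl oxygen and O7, the C6 methyl sits axial in the six-membered chelate and hydride enters anti to it, which gives the C5 alcohol syn to both the C6 methyl and O7.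

**Step 8**
Reactants: 11 allylic alcohol
Product: 12 (3S,4R,5R,6S)-5-(benzyloxy)-3-(tert-butyldimethylsilyloxy)-2,4-dimethyl-6-(triethylsilyloxy)hept-1-ene
Conditions: t-BuMe2SiOTf, 2,6-lutidine, CH2Cl2, −78 to 0 °C
Reagents that add atoms: tert-butyldimethylsilyl trifluoromethanesulfonate, CC(C)(C)[Si](C)(C)OS(=O)(=O)C(F)(F)F
Why: Silylation of a hindered secondary alcohol with the silyl triflate; O5 now carries a group that outlasts the later fluoride release of O8.

**Step 9**
Reactants: 12 bis-silyl alkene
Product: 13 (3S,4R,5R,6S)-5-(benzyloxy)-3-(tert-butyldimethylsilyloxy)-4-methyl-6-(triethylsilyloxy)heptan-2-one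
Conditions: O3, CH2Cl2, −78 °C (to first blue colour); PPh3, −78 °C to rt
Reagents that add atoms: ozone, [O-][O+]=O
Why: Ozonolysis of the 1,1-disubstituted alkene with reductive work-up gives the C4 methyl ketone; stopping at the end point spares the benzyl ether.

**Step 10**
Reactants: 13 methyl ketone; 14 2-trimethylsilyl-1,3-dithiane
Product: 16 2-[(3S,4R,5R,6S)-5-(benzyloxy)-3-(tert-butyldimethylsilyloxy)-4-methyl-6-(triethylsilyloxy)heptan-2-ylidene]-1,3-dithiane, via 2-lithio-2-trimethylsilyl-1,3-dithiane 15 (not isolated)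
Conditions: 14, n-BuLi, THF, −20 °C; 13, −78 °C to rt
Reagents that add atoms: none
Why: Peterson olefination: the silyl-stabilised dithiane anion adds to the ketone and the β-silyl alkoxide loses lithium trimethylsilanolate, which installs C3 as a ketene dithioacetal at the carboxyl oxidation level.

**Step 11**
Reactants: 16 bis-silyl ketene dithioacetal
Product: 17 (2S,3R,4R,5S)-3-(benzyloxy)-5-(tert-butyldimethylsilyloxy)-6-(1,3-dithian-2-ylidene)-4-methylheptan-2-ol
Conditions: Bu4NF, AcOH (1:1), THF, 0 °C
Reagents that add atoms: none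
Why: Fluoride desilylation is faster for the triethylsilyl ether at O8 than for the hindered tert-butyldimethylsilyl ether at O5, and the buffered non-acidic medium leaves the ketene dithioacetal intact.

**Step 12**
Reactants: 17 hydroxy ketene dithioacetal; 18 methanol
Product: 19 2-[(2S,3S,4R,5R,6S)-5-(benzyloxy)-3-(tert-butyldimethylsilyloxy)-2,4,6-trimethyloxan-2-yl]-2-methoxy-1,3-dithiane
Conditions: reticulated vitreous carbon anode, Pt wire cathode, undivided cell, constant current (8 mA, 2.2 F/mol), 0.1 M LiClO4, MeOH–THF (3:7), 2,6-lutidine, rt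
Reagents that add atoms: none
Why: One-electron oxidation at the anode turns the ketene dithioacetal, the only group oxidised at this potential, into a radical cation that the lutidine-activated O8 hydroxyl attacks at C4; loss of a second electron from the C3 dithianyl radical and capture by methanol give the ortho ester, while protons are reduced to H2 at the cathode. The closest known reaction type is the anodic coupling of ketene dithioacetal radical cations with tethered alcohols to give cyclic ethers with tetrasubstituted carbons. Ring A closes 6-exo-trig through a chair in which the C5 silyloxy, C6 methyl, C7 benzyloxy and C8 methyl groups are all equatorial. The new C4 centre is set by allylic 1,3-strain: the sulfur cis to C5 holds H5 in the alkene plane, so O8, tethered through C6, adds to the face that leaves the C4 methyl anti to H5 (axial) and C3 equatorial (4S). The step needs six-ring closure to outrun methanol capture at C4 and needs one alkene face; the intramolecular base-activated hydroxyl, the low methanol content and the conformational lock from the dithiane and the equatorial C5–C8 array should secure both.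

**Step 13**
Reactants: 19 ring A dithio ortho ester
Product: 20 methyl (2S,3S,4R,5R,6S)-5-(benzyloxy)-3-(tert-butyldimethylsilyloxy)-2,4,6-trimethyloxane-2-carboxylate
Conditions: HgCl2, CaCO3, MeCN–H2O (4:1), rt
Reagents that add atoms: water, O
Why: Thiophile-assisted hydrolysis of the S,S,O-ortho ester: divalent mercury removes both sulfur atoms, water supplies the carbonyl oxygen and the methoxy group stays as the methyl ester.

**Step 14**
Reactants: 20 ring A methyl ester
Product: 21 (2S,3S,4R,5R,6S)-5-(benzyloxy)-3-(tert-butyldimethylsilyloxy)-2,4,6-trimethyloxane-2-carbaldehyde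
Conditions: i-Bu2AlH, CH2Cl2, −78 °C; MeOH, then aq. KNaC4H4O6
Reagents that add atoms: none
Why: Partial reduction of an α-alkoxy ester: the aluminate is stabilised by chelation to O8 and collapses to the aldehyde only on work-up; C4 is quaternary, so the aldehyde cannot epimerise.

**Step 15**
Reactants: 22 S-tert-butyl propanethioate
Product: 24 (Z)-1-(tert-butylsulfanyl)-1-(trimethylsilyloxy)prop-1-ene (methyl trans to the silyloxy group), via lithium enolate of the thioester 23 (not isolated)
Conditions: LiN(i-Pr)2, THF, −78 °C; Me3SiCl, −78 °C to rt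
Reagents that add atoms: chlorotrimethylsilane, C[Si](C)(C)Cl
Why: Kinetic enolisation of the thioester with the lithium amide in THF gives the enolate with methyl trans to oxygen, which O-silylation traps as the silyl ketene acetal.

**Step 16**
Reactants: 21 ring A aldehyde; 24 silyl ketene acetal
Product: 25 S-tert-butyl (2R,3S)-3-[(2R,3S,4R,5R,6S)-5-(benzyloxy)-3-(tert-butyldimethylsilyloxy)-2,4,6-trimethyloxan-2-yl]-3-hydroxy-2-methylpropanethioate
Conditions: 21, SnCl4, CH2Cl2, −78 °C; 24, −78 °C; aq. NaHCO3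
Reagents that add atoms: none
Why: Chelation-controlled Mukaiyama aldol reaction: SnCl4 bridges the aldehyde oxygen and O8, the ketene acetal attacks the chelate face that carries the axial C4 methyl and not ring carbon C5 (3S, O3 syn to O8), and the open transition state of this ketene acetal geometry gives the 2,3-anti adduct (2R).

**Step 17**
Reactants: 25 β-hydroxy thioester
Product: 27 7-(benzyloxy)-4-hydroxy-3,4a,6,8-tetramethylhexahydropyrano[3,2-b]pyran-2(3H)-one (botcinin numbering 2R,3S,4R,5S,6R,7R,8S; 3-OH, 7-OBn), via O5-desilylated hydroxy thioester 26 (not isolated)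
Conditions: aq. HF, MeCN, 0 °C to rt; then AgOCOCF3, Na2HPO4, MeCN, rt
Reagents that add atoms: none
Why: Acidic fluoride desilylation frees O5 without retro-aldol cleavage, and silver-assisted thioester activation then drives lactonisation of O5 onto C1, closing ring B as the trans-fused δ-lactone.

**Step 18**
Reactants: 27 hydroxy lactone
Product: 28 3-O-acetyl lactone (botcinin numbering 2R,3S,4S,5S,6R,7R,8S; 3-OAc, 7-OBn)
Conditions: Ac2O, pyridine, DMAP (cat.), CH2Cl2, 0 °C to rt
Reagents that add atoms: acetic anhydride, CC(=O)OC(C)=O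
Why: Acylation of the hindered C3 alcohol under nucleophilic catalysis; O7 is still benzylated, so only O3 is acetylated.

**Step 19**
Reactants: 28 benzyl ether
Product: 29 C7 alcohol of the acetylated bicycle (2R,3S,4S,5S,6R,7R,8S; 3-OAc, 7-OH)
Conditions: H2 (1 atm), Pd/C, EtOAc, rt
Reagents that add atoms: none
Why: Catalytic hydrogenolysis of the benzyl ether frees O7; lactone and acetate are inert.

**Step 20**
Reactants: 30 heptanal; 31 ethynylmagnesium bromide
Product: 32 (±)-non-1-yn-3-ol
Conditions: THF, 0 °C; aq. NH4Cl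
Reagents that add atoms: none
Why: Grignard 1,2-addition of the acetylide to the aldehyde; the carbinol is racemic, which is immaterial because it is oxidised later.

**Step 21**
Reactants: 32 (±)-non-1-yn-3-ol
Product: 33 (±)-triethyl(non-1-yn-3-yloxy)silane
Conditions: Et3SiCl, imidazole, CH2Cl2, 0 °C to rt
Reagents that add atoms: chlorotriethylsilane, CC[Si](Cl)(CC)CC
Why: Routine O-silylation; the ether masks the side-chain hydroxyl during carboxylation and esterification.

**Step 22**
Reactants: 33 silyl ether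
Product: 35 (±)-4-(triethylsilyloxy)dec-2-ynoic acid, via lithium acetylide 34 (not isolated)
Conditions: n-BuLi, THF, −78 °C; CO2, −78 to 0 °C; cold dilute HCl to pH 3
Reagents that add atoms: carbon dioxide, O=C=O
Why: Deprotonation of the terminal alkyne and carboxylation of the lithium acetylide give the ynoic acid.

**Step 23**
Reactants: 29 C7 alcohol; 35 ynoic acid
Product: 36 7-O-[4-(triethylsilyloxy)dec-2-ynoyl] ester of 29 (two epimers at the side-chain carbinol)
Conditions: DCC, DMAP (cat.), CH2Cl2, −20 to 0 °C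
Reagents that add atoms: none
Why: Carbodiimide (Steglich) esterification at low temperature acylates the equatorial C7 alcohol with retention; the silyl ether keeps the side-chain hydroxyl out of the coupling.

**Step 24**
Reactants: 36 silyloxy ynoate
Product: 38 7-O-(4-oxodec-2-ynoyl) ester of 29, via propargylic alcohol 37 (not isolated)
Conditions: CrO3, H2SO4, H2O, acetone, 0 °C
Reagents that add atoms: none
Why: Jones oxidation: the aqueous acid first removes the triethylsilyl group and chromic acid then oxidises the propargylic alcohol to the ynone, which merges the two side-chain epimers.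

**Step 25**
Reactants: 38 ynone ester
Product: 39 Botcinin J
Conditions: H2 (1 atm), Pd/CaCO3 poisoned with Pb(OAc)2, EtOAc, 0 °C, stopped after one equivalent of H2
Reagents that add atoms: none
Why: Syn addition of one equivalent of hydrogen to the alkyne on lead-poisoned palladium (Lindlar-type semihydrogenation) should give the Z-enone, the activated alkyne being reduced faster than the resulting alkene.

**Compound list**
1 | ethyl (S)-lactate | CCOC(=O)[C@H](C)O | starting material
2 | ethyl (S)-2-(triethylsilyloxy)propanoate | CCOC(=O)[C@H](C)O[Si](CC)(CC)CC | intermediate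
3 | (S)-2-(triethylsilyloxy)propanal | O=C[C@H](C)O[Si](CC)(CC)CC | intermediate
4 | (R)-4-benzyl-3-propanoyl-1,3-oxazolidin-2-one | CCC(=O)N1[C@H](Cc2ccccc2)COC1=O | starting material
5 | dibutylboron Z-enolate of 4 (not isolated) | C/C=C(\OB(CCCC)CCCC)N1[C@H](Cc2ccccc2)COC1=O | intermediate
6 | (R)-4-benzyl-3-[(2R,3R,4S)-3-hydroxy-2-methyl-4-(triethylsilyloxy)pentanoyl]-1,3-oxazolidin-2-one | O=C(N1[C@H](Cc2ccccc2)COC1=O)[C@H](C)[C@@H](O)[C@@H](O[Si](CC)(CC)CC)C | intermediate
7 | (2R,3R,4S)-3-hydroxy-N-methoxy-N,2-dimethyl-4-(triethylsilyloxy)pentanamide | CON(C)C(=O)[C@H](C)[C@@H](O)[C@@H](O[Si](CC)(CC)CC)C | intermediate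
8 | (2R,3R,4S)-3-(benzyloxy)-N-methoxy-N,2-dimethyl-4-(triethylsilyloxy)pentanamide | CON(C)C(=O)[C@H](C)[C@@H](OCc1ccccc1)[C@@H](O[Si](CC)(CC)CC)C | intermediate
9 | isopropenylmagnesium bromide | C=C(C)[Mg]Br | starting material
10 | (4R,5R,6S)-5-(benzyloxy)-2,4-dimethyl-6-(triethylsilyloxy)hept-1-en-3-one | C=C(C)C(=O)[C@H](C)[C@@H](OCc1ccccc1)[C@@H](O[Si](CC)(CC)CC)C | intermediate
11 | (3S,4S,5R,6S)-5-(benzyloxy)-2,4-dimethyl-6-(triethylsilyloxy)hept-1-en-3-ol | C=C(C)[C@@H](O)[C@H](C)[C@@H](OCc1ccccc1)[C@@H](O[Si](CC)(CC)CC)C | intermediate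
12 | (3S,4R,5R,6S)-5-(benzyloxy)-3-(tert-butyldimethylsilyloxy)-2,4-dimethyl-6-(triethylsilyloxy)hept-1-ene | C=C(C)[C@@H](O[Si](C)(C)C(C)(C)C)[C@H](C)[C@@H](OCc1ccccc1)[C@@H](O[Si](CC)(CC)CC)C | intermediate
13 | (3S,4R,5R,6S)-5-(benzyloxy)-3-(tert-butyldimethylsilyloxy)-4-methyl-6-(triethylsilyloxy)heptan-2-one | CC(=O)[C@@H](O[Si](C)(C)C(C)(C)C)[C@H](C)[C@@H](OCc1ccccc1)[C@@H](O[Si](CC)(CC)CC)C | intermediate
14 | 2-trimethylsilyl-1,3-dithiane | C[Si](C)(C)C1SCCCS1 | starting material
15 | 2-lithio-2-trimethylsilyl-1,3-dithiane (not isolated) | [Li]C1([Si](C)(C)C)SCCCS1 | intermediate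
16 | 2-[(3S,4R,5R,6S)-5-(benzyloxy)-3-(tert-butyldimethylsilyloxy)-4-methyl-6-(triethylsilyloxy)heptan-2-ylidene]-1,3-dithiane | S1CCCSC1=C(C)[C@@H](O[Si](C)(C)C(C)(C)C)[C@H](C)[C@@H](OCc2ccccc2)[C@@H](O[Si](CC)(CC)CC)C | intermediate
17 | (2S,3R,4R,5S)-3-(benzyloxy)-5-(tert-butyldimethylsilyloxy)-6-(1,3-dithian-2-ylidene)-4-methylheptan-2-ol | S1CCCSC1=C(C)[C@@H](O[Si](C)(C)C(C)(C)C)[C@H](C)[C@@H](OCc2ccccc2)[C@@H](O)C | intermediate
18 | methanol | CO | starting material
19 | 2-[(2S,3S,4R,5R,6S)-5-(benzyloxy)-3-(tert-butyldimethylsilyloxy)-2,4,6-trimethyloxan-2-yl]-2-methoxy-1,3-dithiane | COC1(SCCCS1)[C@@]2(C)O[C@@H](C)[C@H](OCc3ccccc3)[C@@H](C)[C@@H]2O[Si](C)(C)C(C)(C)C | intermediate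
20 | methyl (2S,3S,4R,5R,6S)-5-(benzyloxy)-3-(tert-butyldimethylsilyloxy)-2,4,6-trimethyloxane-2-carboxylate | COC(=O)[C@@]1(C)O[C@@H](C)[C@H](OCc2ccccc2)[C@@H](C)[C@@H]1O[Si](C)(C)C(C)(C)C | intermediate
21 | (2S,3S,4R,5R,6S)-5-(benzyloxy)-3-(tert-butyldimethylsilyloxy)-2,4,6-trimethyloxane-2-carbaldehyde | O=C[C@@]1(C)O[C@@H](C)[C@H](OCc2ccccc2)[C@@H](C)[C@@H]1O[Si](C)(C)C(C)(C)C | intermediate
22 | S-tert-butyl propanethioate | CCC(=O)SC(C)(C)C | starting material
23 | lithium enolate of 22, methyl trans to OLi (not isolated) | C/C=C(\SC(C)(C)C)O[Li] | intermediate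
24 | (Z)-1-(tert-butylsulfanyl)-1-(trimethylsilyloxy)prop-1-ene, methyl trans to the silyloxy group | C/C=C(\SC(C)(C)C)O[Si](C)(C)C | intermediate
25 | S-tert-butyl (2R,3S)-3-[(2R,3S,4R,5R,6S)-5-(benzyloxy)-3-(tert-butyldimethylsilyloxy)-2,4,6-trimethyloxan-2-yl]-3-hydroxy-2-methylpropanethioate | CC(C)(C)SC(=O)[C@H](C)[C@H](O)[C@@]1(C)O[C@@H](C)[C@H](OCc2ccccc2)[C@@H](C)[C@@H]1O[Si](C)(C)C(C)(C)C | intermediate
26 | O5-desilylated derivative of 25 (3,5-dihydroxy thioester; not isolated) | CC(C)(C)SC(=O)[C@H](C)[C@H](O)[C@@]1(C)O[C@@H](C)[C@H](OCc2ccccc2)[C@@H](C)[C@@H]1O | intermediate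
27 | 7-(benzyloxy)-4-hydroxy-3,4a,6,8-tetramethylhexahydropyrano[3,2-b]pyran-2(3H)-one; botcinin numbering 2R,3S,4R,5S,6R,7R,8S (3-OH, 7-OBn) | O(Cc3ccccc3)[C@@H]1[C@@H](C)[C@@H]2OC(=O)[C@H](C)[C@H](O)[C@@]2(C)O[C@H]1C | intermediate
28 | 3-O-acetate of 27; botcinin numbering 2R,3S,4S,5S,6R,7R,8S (3-OAc, 7-OBn) | O(Cc3ccccc3)[C@@H]1[C@@H](C)[C@@H]2OC(=O)[C@H](C)[C@H](OC(C)=O)[C@@]2(C)O[C@H]1C | intermediate
29 | 4-acetoxy-7-hydroxy-3,4a,6,8-tetramethylhexahydropyrano[3,2-b]pyran-2(3H)-one; botcinin numbering 2R,3S,4S,5S,6R,7R,8S (3-OAc, 7-OH) | O[C@@H]1[C@@H](C)[C@@H]2OC(=O)[C@H](C)[C@H](OC(C)=O)[C@@]2(C)O[C@H]1C | intermediate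
30 | heptanal | CCCCCCC=O | starting material
31 | ethynylmagnesium bromide | C#C[Mg]Br | starting material
32 | (±)-non-1-yn-3-ol | CCCCCCC(O)C#C | intermediate
33 | (±)-triethyl(non-1-yn-3-yloxy)silane | CCCCCCC(O[Si](CC)(CC)CC)C#C | intermediate
34 | lithium acetylide of 33 (not isolated) | CCCCCCC(O[Si](CC)(CC)CC)C#C[Li] | intermediate
35 | (±)-4-(triethylsilyloxy)dec-2-ynoic acid | CCCCCCC(O[Si](CC)(CC)CC)C#CC(=O)O | intermediate
36 | 7-O-[4-(triethylsilyloxy)dec-2-ynoyl] ester of 29 (two epimers at the side-chain carbinol) | CCCCCCC(O[Si](CC)(CC)CC)C#CC(=O)O[C@@H]1[C@@H](C)[C@@H]2OC(=O)[C@H](C)[C@H](OC(C)=O)[C@@]2(C)O[C@H]1C | intermediate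
37 | 7-O-(4-hydroxydec-2-ynoyl) ester of 29 (not isolated) | CCCCCCC(O)C#CC(=O)O[C@@H]1[C@@H](C)[C@@H]2OC(=O)[C@H](C)[C@H](OC(C)=O)[C@@]2(C)O[C@H]1C | intermediate
38 | 7-O-(4-oxodec-2-ynoyl) ester of 29 | CCCCCCC(=O)C#CC(=O)O[C@@H]1[C@@H](C)[C@@H]2OC(=O)[C@H](C)[C@H](OC(C)=O)[C@@]2(C)O[C@H]1C | intermediate
39 | Botcinin J (2R,3S,4S,5S,6R,7R,8S; 7-O-[(Z)-4-oxodec-2-enoyl]) | CCCCCCC(=O)/C=C\C(=O)O[C@@H]1[C@@H](C)[C@@H]2OC(=O)[C@H](C)[C@H](OC(C)=O)[C@@]2(C)O[C@H]1C | target

**Step count**
Total: 25 steps. Longest linear sequence: 21 steps (steps 1–14, 16–19, 23–25); step 15 and steps 20–22 are side branches.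

**Steps most likely to fail**

1. Step 12 (anodic ring A closure). The radical cation may be captured by methanol at C4 before the ring closes, O8 may add to the other alkene face, or sulfur may be oxidised further. Fallback, setting out from ketone 13 and returning at aldehyde 21, with normal polarity at C4: the kinetic lithium enolate of 13 (LiN(SiMe3)2, THF, −78 °C, deprotonation on the methyl side) would be hydroxylated with 2-(phenylsulfonyl)-3-phenyloxaziridine to the α-hydroxy ketone F1. Pyridinium p-toluenesulfonate in methanol would remove the O8 silyl group and close the cyclic methyl ketal F2. AlMe3 with Me3SiOTf in CH2Cl2 would ionise the ketal to the ring oxocarbenium ion and deliver methyl axially, giving the ring A carbinol F3 with the C4 methyl axial and C3 equatorial. Dess–Martin oxidation of F3 would give 21.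

2. Step 16 (chelation-controlled aldol). Incomplete chelation would let addition occur on the other aldehyde face (C3 epimer), the anti simple selectivity may erode, and the Lewis acid may strip the O5 silyl ether. Fallback, setting out from aldehyde 21 and returning at lactone 27, in which C3 and C2 are set in separate steps: isopropenylmagnesium bromide 9 would add to 21 precomplexed with MgBr2·OEt2 in CH2Cl2 at −78 °C under chelate control to give the allylic alcohol F4 (3S). Hydroboration of the 1,1-disubstituted alkene with 9-BBN, then NaOH/H2O2, should give the 2,3-anti diol F5 by attack anti to the bulky ring substituent in the conformer that minimises allylic strain. Aqueous HF in MeCN would remove the O5 silyl group to give the triol F6. TEMPO with PhI(OAc)2 would oxidise the primary alcohol and close the lactol to the lactone 27.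

3. Step 25 (semihydrogenation of the ynone). The activated alkene may be reduced further to the saturated keto ester, or the Z-enone may isomerise to the E-isomer on the catalyst or during isolation. Fallback, setting out from silyloxy ynoate 36 and returning at target 39, with the order of reduction and oxidation reversed: semihydrogenation of the less activated alkyne of 36 (H2, Pd/CaCO3 with Pb(OAc)2, quinoline, EtOAc) would give the Z-silyloxy enoate F7. Buffered HF·pyridine at 0 °C would free the Z-hydroxy enoate F8, which would be oxidised at once with Dess–Martin periodinane and NaHCO3 to 39 before it can lactonise to a butenolide.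

**Further compounds**
F1 | step 12 | (3S,4R,5R,6S)-5-(benzyloxy)-3-(tert-butyldimethylsilyloxy)-1-hydroxy-4-methyl-6-(triethylsilyloxy)heptan-2-one | OCC(=O)[C@@H](O[Si](C)(C)C(C)(C)C)[C@H](C)[C@@H](OCc1ccccc1)[C@@H](O[Si](CC)(CC)CC)C
F2 | step 12 | [(3S,4R,5R,6S)-5-(benzyloxy)-3-(tert-butyldimethylsilyloxy)-2-methoxy-4,6-dimethyloxan-2-yl]methanol (anomeric mixture) | COC1(CO)O[C@@H](C)[C@H](OCc2ccccc2)[C@@H](C)[C@@H]1O[Si](C)(C)C(C)(C)C
F3 | step 12 | [(2R,3S,4R,5R,6S)-5-(benzyloxy)-3-(tert-butyldimethylsilyloxy)-2,4,6-trimethyloxan-2-yl]methanol | OC[C@@]1(C)O[C@@H](C)[C@H](OCc2ccccc2)[C@@H](C)[C@@H]1O[Si](C)(C)C(C)(C)C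
F4 | step 16 | (S)-1-[(2R,3S,4R,5R,6S)-5-(benzyloxy)-3-(tert-butyldimethylsilyloxy)-2,4,6-trimethyloxan-2-yl]-2-methylprop-2-en-1-ol | C=C(C)[C@H](O)[C@@]1(C)O[C@@H](C)[C@H](OCc2ccccc2)[C@@H](C)[C@@H]1O[Si](C)(C)C(C)(C)C
F5 | step 16 | 2,3-anti 1,3-diol from hydroboration of F4 (C1 primary alcohol, O5 silylated) | OC[C@H](C)[C@H](O)[C@@]1(C)O[C@@H](C)[C@H](OCc2ccccc2)[C@@H](C)[C@@H]1O[Si](C)(C)C(C)(C)C
F6 | step 16 | O5-desilylated triol from F5 | OC[C@H](C)[C@H](O)[C@@]1(C)O[C@@H](C)[C@H](OCc2ccccc2)[C@@H](C)[C@@H]1O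
F7 | step 25 | 7-O-[(Z)-4-(triethylsilyloxy)dec-2-enoyl] ester of 29 | CCCCCCC(O[Si](CC)(CC)CC)/C=C\C(=O)O[C@@H]1[C@@H](C)[C@@H]2OC(=O)[C@H](C)[C@H](OC(C)=O)[C@@]2(C)O[C@H]1C
F8 | step 25 | 7-O-[(Z)-4-hydroxydec-2-enoyl] ester of 29 | CCCCCCC(O)/C=C\C(=O)O[C@@H]1[C@@H](C)[C@@H]2OC(=O)[C@H](C)[C@H](OC(C)=O)[C@@]2(C)O[C@H]1C
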